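**Strategy.** The flavonol is traced back to a saturated chromanone opened at the C4–C4a bond. The key step closes ring C by intramolecular Friedel–Crafts acylation. It exploits the fact that C4a is the only unsubstituted carbon of the otherwise fully oxygenated ring A and lies ortho to O1, so a carboxyl group tethered through O1–C2–C3 can attack only there. The precursor is 2-acetoxy-3-(4-methoxyphenyl)-3-(2,3,4,5-tetramethoxyphenoxy)propanoic acid. In it, C2 and C3 of the future heterocycle already carry the anisyl ring B and the oxygen function, taken from C3 and C2 of an anisyl glycidate opened by 2,3,4,5-tetramethoxyphenol. Deacetylation and dehydrogenation then aromatise the pyranone.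

Key step: step 5

Assumption: 1 and 5 are taken as catalogue chemicals, and 5 is used as the racemic trans isomer. From 6 onward every intermediate is racemic and its two stereocentres are left unassigned, because both become sp2 carbons in 13. The SN2 opening should favour the anti-opened (2R*,3R*) diastereomer, but partial scrambling at the p-methoxybenzylic carbon is tolerated.

Step 1
Reactants: 1 1,2,3,4-tetramethoxybenzene
Product: 4 2,3,4,5-tetramethoxyphenol, via aryllithium 2 (not isolated), via dimethyl arylboronate 3 (not isolated)
Conditions: n-BuLi, TMEDA, THF, 0 °C; B(OMe)3, −78 °C → rt; AcOH, 30% aq. H2O2, 0 °C → rt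
Reagents that add atoms: hydrogen peroxide, OO
Why: Directed ortho-metalation at one of the two equivalent C–H positions next to a methoxy group, borylation of the aryllithium and oxidative boron-to-oxygen aryl shift (boronate oxidation) should give the phenol as a single regioisomer, with no stereocentre formed.

Step 2
Reactants: 4 2,3,4,5-tetramethoxyphenol; 5 methyl trans-3-(4-methoxyphenyl)oxirane-2-carboxylate
Product: 6 methyl 2-hydroxy-3-(4-methoxyphenyl)-3-(2,3,4,5-tetramethoxyphenoxy)propanoate
Conditions: Cs2CO3 (0.2 equiv), DMF, 60 °C, argon
Reagents that add atoms: none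
Why: Base-catalysed SN2-type epoxide opening (phenoxide O-alkylation) should occur at the p-methoxybenzylic C3, the usual site for heteroatom nucleophiles on 3-arylglycidates, with inversion there so that the anti-opened (2R*,3R*) racemate should predominate, while the dipolar aprotic medium favours O- over C-alkylation and the phenol re-protonates the product alkoxide so the base turns over.

Step 3
Reactants: 6 methyl 2-hydroxy-3-(4-methoxyphenyl)-3-(2,3,4,5-tetramethoxyphenoxy)propanoate
Product: 7 2-hydroxy-3-(4-methoxyphenyl)-3-(2,3,4,5-tetramethoxyphenoxy)propanoic acid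
Conditions: LiOH, THF/H2O, 0 °C → rt; then 1 M HCl to pH 3 at 0 °C
Reagents that add atoms: lithium hydroxide, [Li+].[OH-]
Why: Ester saponification (acyl–oxygen cleavage by hydroxide) at low temperature should leave the aryl ethers untouched, and any epimerisation of the existing centres is without consequence.

Step 4
Reactants: 7 2-hydroxy-3-(4-methoxyphenyl)-3-(2,3,4,5-tetramethoxyphenoxy)propanoic acid
Product: 9 2-acetoxy-3-(4-methoxyphenyl)-3-(2,3,4,5-tetramethoxyphenoxy)propanoic acid, via acetic mixed anhydride 8 (not isolated)
Conditions: Ac2O (2.5 equiv), pyridine, CH2Cl2, 0 °C → rt; then H2O, rt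
Reagents that add atoms: acetic anhydride, CC(=O)OC(C)=O
Why: Pyridine-mediated O-acetylation (nucleophilic acyl substitution) esterifies the secondary alcohol and turns the carboxyl group into its acetic mixed anhydride, which aqueous pyridine should cleave at the less hindered acetyl carbonyl to return the free acid without touching the stereocentres.

Step 5
Reactants: 9 2-acetoxy-3-(4-methoxyphenyl)-3-(2,3,4,5-tetramethoxyphenoxy)propanoic acid
Product: 11 3-acetoxy-5,6,7,8-tetramethoxy-2-(4-methoxyphenyl)chroman-4-one, via mixed trifluoroacetic anhydride 10 (not isolated)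
Conditions: TFAA (1.5 equiv), CH2Cl2, 0 °C → rt
Reagents that add atoms: none
Why: TFAA converts the carboxyl group of 9 into the mixed trifluoroacetic anhydride 10, whose acyl carbon (as the anhydride or its acylium ion pair) is attacked by C6 of the tetramethoxyphenoxy ring, the future C4a, and proton loss from the arenium ion gives the aryl ketone. The closest known reaction type is the trifluoroacetic anhydride-mediated intramolecular Friedel–Crafts acylation of 3-aryloxypropanoic acids to chroman-4-ones. Ring C closes in a 6-exo-trig mode, the carbonyl oxygen staying outside the new six-membered ring. No stereocentre is created; the two existing centres are carried through unassigned, the one next to the new ketone being epimerisable, which is harmless because both become sp2 in the last step. Regioselectivity is secured because the phenoxy ring offers a single C–H, ortho to the ether oxygen and ortho and para to methoxy groups, whereas the anisyl ring could only close a five-membered ring at a position meta to its methoxy group. The chemoselectivity needed, acylation ahead of acid-induced ionisation of the p-methoxybenzylic C–O bond, rests on the high nucleophilicity of that carbon, on the inductive destabilisation of the benzylic cation by the vicinal acetoxy and acyl groups, and on a medium free of Lewis acid at 0 °C.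

Step 6
Reactants: 11 3-acetoxy-5,6,7,8-tetramethoxy-2-(4-methoxyphenyl)chroman-4-one
Product: 13 3-hydroxy-5,6,7,8-tetramethoxy-2-(4-methoxyphenyl)-4H-chromen-4-one, via 3-hydroxyflavanone 12 (not isolated)
Conditions: K2CO3 (2 equiv), MeOH, O2 (1 atm), rt; then 1 M HCl to pH 5
Reagents that add atoms: none
Why: Carbonate-mediated methanolysis (transesterification) frees the 3-hydroxyl, and the enediolate of the resulting α-ketol should be autoxidised by O2 to the 3,4-dione, which tautomerises to the aromatic flavonol as in the second stage of the Algar–Flynn–Oyamada reaction, erasing both stereocentres.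

**Compound list**

1 | 1,2,3,4-tetramethoxybenzene | COc1ccc(OC)c(OC)c1OC | starting material
2 | (2,3,4,5-tetramethoxyphenyl)lithium (not isolated) | [Li]c1cc(OC)c(OC)c(OC)c1OC | intermediate
3 | dimethyl (2,3,4,5-tetramethoxyphenyl)boronate (not isolated) | COB(OC)c1cc(OC)c(OC)c(OC)c1OC | intermediate
4 | 2,3,4,5-tetramethoxyphenol | COc1cc(O)c(OC)c(OC)c1OC | intermediate
5 | methyl trans-3-(4-methoxyphenyl)oxirane-2-carboxylate, racemic (2R*,3S*), one enantiomer drawn | COC(=O)[C@@H]1O[C@H]1c1ccc(OC)cc1 | starting material
6 | methyl 2-hydroxy-3-(4-methoxyphenyl)-3-(2,3,4,5-tetramethoxyphenoxy)propanoate, racemic, C2 and C3 unassigned (anti-opened 2R*,3R* isomer expected to predominate) | COC(=O)C(O)C(Oc1cc(OC)c(OC)c(OC)c1OC)c1ccc(OC)cc1 | intermediate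
7 | 2-hydroxy-3-(4-methoxyphenyl)-3-(2,3,4,5-tetramethoxyphenoxy)propanoic acid, racemic, C2 and C3 unassigned | OC(=O)C(O)C(Oc1cc(OC)c(OC)c(OC)c1OC)c1ccc(OC)cc1 | intermediate
8 | acetic 2-acetoxy-3-(4-methoxyphenyl)-3-(2,3,4,5-tetramethoxyphenoxy)propanoic anhydride, racemic, unassigned (not isolated) | CC(=O)OC(=O)C(OC(C)=O)C(Oc1cc(OC)c(OC)c(OC)c1OC)c1ccc(OC)cc1 | intermediate
9 | 2-acetoxy-3-(4-methoxyphenyl)-3-(2,3,4,5-tetramethoxyphenoxy)propanoic acid, racemic, C2 and C3 unassigned | COc1ccc(C(Oc2cc(OC)c(OC)c(OC)c2OC)C(OC(C)=O)C(=O)O)cc1 | intermediate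
10 | 2-acetoxy-3-(4-methoxyphenyl)-3-(2,3,4,5-tetramethoxyphenoxy)propanoic trifluoroacetic anhydride, racemic, unassigned (not isolated) | COc1ccc(C(Oc2cc(OC)c(OC)c(OC)c2OC)C(OC(C)=O)C(=O)OC(=O)C(F)(F)F)cc1 | intermediate
11 | 3-acetoxy-5,6,7,8-tetramethoxy-2-(4-methoxyphenyl)chroman-4-one, racemic, C2 and C3 unassigned | COc1ccc(C2Oc3c(OC)c(OC)c(OC)c(OC)c3C(=O)C2OC(C)=O)cc1 | intermediate
12 | 3-hydroxy-5,6,7,8-tetramethoxy-2-(4-methoxyphenyl)chroman-4-one, racemic, unassigned (not isolated) | COc1ccc(C2Oc3c(OC)c(OC)c(OC)c(OC)c3C(=O)C2O)cc1 | intermediate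
13 | 3-hydroxy-5,6,7,8-tetramethoxy-2-(4-methoxyphenyl)-4H-chromen-4-one (no stereocentre) | COc1ccc(-c2oc3c(OC)c(OC)c(OC)c(OC)c3c(=O)c2O)cc1 | target

**Step count and risks**

Total steps: 6. Longest linear sequence: 6 steps (1 → 4 → 6 → 7 → 9 → 11 → 13), with 5 entering at step 2.

Steps most likely to fail:

1. Step 5 (key step). Acid-induced ionisation of the p-methoxybenzylic C–O bond, leading to loss or O-to-C migration of the aryl group, may outpace ring closure. Fallback: the pyranone would be built from phenol 4 by the chalcone route, which never passes through an sp3 benzylic ether. C-acetylation of 4 at its only free carbon (AcOH, BF3·OEt2, heat) should give 1-(2-hydroxy-3,4,5,6-tetramethoxyphenyl)ethanone F1. Claisen–Schmidt condensation with 4-methoxybenzaldehyde (KOH, EtOH) should give (E)-1-(2-hydroxy-3,4,5,6-tetramethoxyphenyl)-3-(4-methoxyphenyl)prop-2-en-1-one F2. Oxidative cyclisation (catalytic I2, DMSO, 120 °C) should give 5,6,7,8-tetramethoxy-2-(4-methoxyphenyl)-4H-chromen-4-one F3. Epoxidation of the C2–C3 double bond with dimethyldioxirane in acetone should give 2,3-epoxy-5,6,7,8-tetramethoxy-2-(4-methoxyphenyl)chroman-4-one F4, whose acid-catalysed isomerisation (catalytic TsOH) delivers the flavonol. A direct Algar–Flynn–Oyamada oxidation of F2 is avoided because the methoxy group flanking the carbonyl tends to divert such chalcones to aurones. This fallback sets out from 4 and returns to the route at 13.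

2. Step 2. The phenoxide may attack with poor chemoselectivity (C-alkylation, ester exchange) or the catalytic cycle may stall, so that the glycidate decomposes before it is opened. Fallback: the ether is formed by activating the alcohol instead of the epoxide. Acid-catalysed hydration of 5 (catalytic H2SO4, THF/H2O) should give methyl 2,3-dihydroxy-3-(4-methoxyphenyl)propanoate F5. A Mitsunobu etherification with 4 (PPh3, DIAD, THF, 0 °C) should then engage the benzylic β-hydroxyl selectively, since the α-hydroxyl of a 2,3-dihydroxy ester is deactivated by the ester group. This fallback sets out from 5 and returns to the route at 6.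

3. Step 6. The enolate of the dihydroflavonol may open ring C and re-close to a five-membered ring, or the flavonolate may be oxidised further, in competition with the wanted dehydrogenation. Fallback: the order of events is reversed so that no free α-ketol is exposed to base and oxygen. Dehydrogenation of 11 by hydride abstraction from the doubly activated C2–H (DDQ, 1,4-dioxane, 80 °C) should give 3-acetoxy-5,6,7,8-tetramethoxy-2-(4-methoxyphenyl)-4H-chromen-4-one F6, and brief methanolysis of this enol acetate (K2CO3, MeOH, argon, rt) should give the flavonol. This fallback sets out from 11 and returns to the route at 13.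

**Further compounds**

F1 | step 5 | 1-(2-hydroxy-3,4,5,6-tetramethoxyphenyl)ethanone | CC(=O)c1c(O)c(OC)c(OC)c(OC)c1OC
F2 | step 5 | (E)-1-(2-hydroxy-3,4,5,6-tetramethoxyphenyl)-3-(4-methoxyphenyl)prop-2-en-1-one | COc1ccc(/C=C/C(=O)c2c(O)c(OC)c(OC)c(OC)c2OC)cc1
F3 | step 5 | 5,6,7,8-tetramethoxy-2-(4-methoxyphenyl)-4H-chromen-4-one | COc1ccc(-c2cc(=O)c3c(OC)c(OC)c(OC)c(OC)c3o2)cc1
F4 | step 5 | 2,3-epoxy-5,6,7,8-tetramethoxy-2-(4-methoxyphenyl)chroman-4-one, racemic (epoxide necessarily cis-fused) | COc1ccc(C23OC2C(=O)c2c(OC)c(OC)c(OC)c(OC)c2O3)cc1
F5 | step 2 | methyl 2,3-dihydroxy-3-(4-methoxyphenyl)propanoate, racemic, C2 and C3 unassigned | COC(=O)C(O)C(O)c1ccc(OC)cc1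
F6 | step 6 | 3-acetoxy-5,6,7,8-tetramethoxy-2-(4-methoxyphenyl)-4H-chromen-4-one | COc1ccc(-c2oc3c(OC)c(OC)c(OC)c(OC)c3c(=O)c2OC(C)=O)cc1
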